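**Retrosynthetic overview**

1. The target is a depside: ring B (C1 CO2H, C2 OH, C4 O-acyl, C6 pentyl, i.e. olivetolic acid) is esterified at O4 by the ring A acid. The last operations are O-methylation at C4', chlorination at C3' and cleavage of the ring B ester.
2. The strategy rests on ring A (C1' bearing the ester carbonyl C7', C2' OH, C3' Cl, C4' OMe, C5' H, C6' pentyl). Its 2,4-dioxygenated 6-alkylbenzoate pattern is that of a folded tetraketide: C1'–C6' are C2–C7 of a 3,5,7-trioxododecanoyl chain and C7' is chain C1.
3. Key disconnection: the C1'–C6' bond (chain C2 to chain C7), made by aldol closure and dehydration of the chain while it already sits as an aryl ester on O4 of ring B. Ring A is the only ring formed; ring B is bought.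
4. The aryl triketo ester comes from an acylketene, released by thermolysis of a 6-(2,4-dioxononyl)dioxinone and captured by the 4-OH of tert-butyl olivetolate. The dioxinone is built by two Claisen-type acylations of 2,2,6-trimethyl-4H-1,3-dioxin-4-one (acetyl, then hexanoyl).

Key step: step 6

Remark on the chemistry: the target has no stereocenter; ring B is carried as its tert-butyl ester with the 2-OH free, because this hydroxyl is hydrogen-bonded to the ester carbonyl and should stay out of the acylation, methylation and chlorination, whereas protecting it beside the more reactive 4-OH would cost three extra steps; the hexanoyl unit is delivered as its Weinreb amide so that the dianion acylation stops at the ketone.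

**Route**

Step 1
Reactants: 1 2,2,6-trimethyl-4H-1,3-dioxin-4-one; 2 acetyl chloride
Product: 3 2,2-dimethyl-6-(2-oxopropyl)-4H-1,3-dioxin-4-one
Conditions: 1 (2 equiv), LiN(SiMe3)2 (2 equiv), THF, −78 °C; then 2 (1 equiv), −78 °C; aq. NH4Cl
Reagents that add atoms: none
Why: LiN(SiMe3)2 deprotonates the 6-methyl group to the vinylogous dienolate, which undergoes γ-selective C-acylation (crossed Claisen-type acylation) with acetyl chloride; the dienolate is used in twofold amount because 3 is more acidic than 1.

Step 2
Reactants: 4 hexanoyl chloride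
Product: 5 N-methoxy-N-methylhexanamide
Conditions: MeNHOMe·HCl, K2CO3, CH2Cl2/H2O, 0 °C to rt
Reagents that add atoms: N,O-dimethylhydroxylamine hydrochloride, CNOC.Cl
Why: Schotten–Baumann N-acylation of the hydroxylamine by the acid chloride gives the Weinreb amide without complication.

Step 3
Reactants: 3 2,2-dimethyl-6-(2-oxopropyl)-4H-1,3-dioxin-4-one; 5 N-methoxy-N-methylhexanamide
Product: 6 6-(2,4-dioxononyl)-2,2-dimethyl-4H-1,3-dioxin-4-one
Conditions: 3, LiN(iPr)2 (2.1 equiv), THF, −78 °C; then 5, −78 to −20 °C; 1 M HCl
Reagents that add atoms: none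
Why: Two equivalents of LiN(iPr)2 give the 1,3-dianion of the keto-dioxinone, whose terminal, last-formed carbanion is acylated by the Weinreb amide (Claisen-type acylation of a β-dicarbonyl dianion); the chelated tetrahedral adduct persists until the quench, so the acidic diketone does not consume dianion.

Step 4
Reactants: 7 olivetolic acid (2,4-dihydroxy-6-pentylbenzoic acid)
Product: 8 tert-butyl 2,4-dihydroxy-6-pentylbenzoate
Conditions: Cl3CC(=NH)OtBu (2 equiv), THF/cyclohexane, rt
Reagents that add atoms: tert-butyl 2,2,2-trichloroacetimidate, CC(C)(C)OC(=N)C(Cl)(Cl)Cl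
Why: In this trichloroacetimidate esterification the carboxylic acid itself protonates the imidate and the carboxylate captures the tert-butyl cation at room temperature without added acid, so the phenols should not be etherified and the decarboxylation-prone acid is never heated.

Step 5
Reactants: 6 6-(2,4-dioxononyl)-2,2-dimethyl-4H-1,3-dioxin-4-one; 8 tert-butyl 2,4-dihydroxy-6-pentylbenzoate
Product: 10 tert-butyl 2-hydroxy-6-pentyl-4-[(3,5,7-trioxododecanoyl)oxy]benzoate, via acylketene 9 (not isolated)
Conditions: 8 (1.5 equiv), toluene, 110 °C, N2 stream; concentrate, use crude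
Reagents that add atoms: none
Why: Retro-[4+2] fragmentation of the dioxinone releases acetone and acylketene 9, which is trapped (acylketene capture, as in the thermal acetoacetylation of phenols) by the unhindered 4-OH of 8 and not by the 2-OH, which is hydrogen-bonded to the ester and flanked by it; the excess of phenol competes with capture of the ketene by its own enol.

Step 6
Reactants: 10 tert-butyl 2-hydroxy-6-pentyl-4-[(3,5,7-trioxododecanoyl)oxy]benzoate
Product: 12 tert-butyl 4-[(2,4-dihydroxy-6-pentylbenzoyl)oxy]-2-hydroxy-6-pentylbenzoate, via aldol adduct 11 (not isolated)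
Conditions: Et3N (2 equiv), CH2Cl2, 0 °C to rt; then 1 M aq. HCl, rt
Reagents that add atoms: none
Why: Triethylamine converts the triketo ester into its enolates, and chain C2 (between the ester carbonyl C1 and the C3 ketone) adds to the C7 ketone to form the C1'–C6' bond; β-elimination of water from adduct 11 and enolization of the C3 and C5 carbonyls then give the aromatic ring, which makes the sequence irreversible. The closest known reaction type is the base-mediated aldol aromatization of 3,5,7-triketo esters to resorcylates, here run on an aryl ester in place of an alkyl ester. Ring A closes in a 6-(enolendo)-exo-trig aldol mode. No stereocenter remains in 12, since the two in 11 are lost on dehydration. The step needs the C2-to-C7 aldol closure to outrun loss of the ring B phenoxide (C6-to-C1 Claisen closure to an acylphloroglucinol, O-acylation by the C5 enol to a 4-hydroxy-2-pyranone, or E1cB collapse to the acylketene); this should be secured by the higher electrophilicity of the C7 ketone compared with the ester carbonyl, by the weak amine base at 0 °C and by the aromatization that drains the aldol adduct from the equilibrium. Chain C8 on the pentyl side is only singly activated and is not enolized by triethylamine, so a C8-to-C3 aldol closure is not expected.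

Step 7
Reactants: 12 tert-butyl 4-[(2,4-dihydroxy-6-pentylbenzoyl)oxy]-2-hydroxy-6-pentylbenzoate
Product: 13 tert-butyl 2-hydroxy-4-[(2-hydroxy-4-methoxy-6-pentylbenzoyl)oxy]-6-pentylbenzoate
Conditions: MeI (1.1 equiv), K2CO3 (1.2 equiv), acetone, rt
Reagents that add atoms: iodomethane, CI
Why: In this Williamson etherification the 4'-OH, para to the ester carbonyl and the only phenol not hydrogen-bonded to a carbonyl group, is the most acidic and accessible, so one equivalent of MeI should methylate it and leave the chelated 2'-OH and 2-OH.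

Step 8
Reactants: 13 tert-butyl 2-hydroxy-4-[(2-hydroxy-4-methoxy-6-pentylbenzoyl)oxy]-6-pentylbenzoate
Product: 14 tert-butyl 4-[(3-chloro-2-hydroxy-4-methoxy-6-pentylbenzoyl)oxy]-2-hydroxy-6-pentylbenzoate
Conditions: SO2Cl2 (1.05 equiv), 2,2,6,6-tetramethylpiperidine (10 mol %), toluene, 0 °C to rt
Reagents that add atoms: sulfuryl chloride, O=S(=O)(Cl)Cl
Why: The amine-catalysed chlorination with SO2Cl2 is the known ortho-selective electrophilic chlorination of phenols, in which chlorine is delivered from an amine-bound species hydrogen-bonded to the phenolic OH, so ring A (activated by 2'-OH and 4'-OMe and far more electron-rich than the acyloxy-substituted ring B) should be chlorinated at C3', its only free position ortho to the hydroxyl, and not at C5' para to it.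

Step 9
Reactants: 14 tert-butyl 4-[(3-chloro-2-hydroxy-4-methoxy-6-pentylbenzoyl)oxy]-2-hydroxy-6-pentylbenzoate
Product: 15 4-[(3-chloro-2-hydroxy-4-methoxy-6-pentylbenzoyl)oxy]-2-hydroxy-6-pentylbenzoic acid (target)
Conditions: CF3CO2H/CH2Cl2 (1:4), 0 °C to rt
Reagents that add atoms: none
Why: Acidolysis of the tert-butyl ester (alkyl–oxygen cleavage with loss of 2-methylpropene) leaves the aryl ester, the aryl chloride and the methyl ether untouched, and short exposure at or below room temperature should avoid protodecarboxylation of the salicylic acid, whose ring is deactivated by the 4-acyloxy group.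

**Compound list**

1 | 2,2,6-trimethyl-4H-1,3-dioxin-4-one | CC1=CC(=O)OC(C)(C)O1 | starting material
2 | acetyl chloride | CC(=O)Cl | starting material
3 | 2,2-dimethyl-6-(2-oxopropyl)-4H-1,3-dioxin-4-one | CC(=O)CC1=CC(=O)OC(C)(C)O1 | intermediate
4 | hexanoyl chloride | CCCCCC(=O)Cl | starting material
5 | N-methoxy-N-methylhexanamide | CCCCCC(=O)N(C)OC | intermediate
6 | 6-(2,4-dioxononyl)-2,2-dimethyl-4H-1,3-dioxin-4-one | CCCCCC(=O)CC(=O)CC1=CC(=O)OC(C)(C)O1 | intermediate
7 | olivetolic acid (2,4-dihydroxy-6-pentylbenzoic acid) | CCCCCc1cc(O)cc(O)c1C(=O)O | starting material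
8 | tert-butyl 2,4-dihydroxy-6-pentylbenzoate | CCCCCc1cc(O)cc(O)c1C(=O)OC(C)(C)C | intermediate
9 | acylketene dodec-1-ene-1,3,5,7-tetrone (formed in the flask) | CCCCCC(=O)CC(=O)CC(=O)C=C=O | intermediate
10 | tert-butyl 2-hydroxy-6-pentyl-4-[(3,5,7-trioxododecanoyl)oxy]benzoate | CCCCCC(=O)CC(=O)CC(=O)CC(=O)Oc1cc(O)c(C(=O)OC(C)(C)C)c(CCCCC)c1 | intermediate
11 | tert-butyl 2-hydroxy-4-[(2-hydroxy-4,6-dioxo-2-pentylcyclohexane-1-carbonyl)oxy]-6-pentylbenzoate (aldol adduct, mixture of stereoisomers, formed in the flask) | CCCCCC1(O)CC(=O)CC(=O)C1C(=O)Oc1cc(O)c(C(=O)OC(C)(C)C)c(CCCCC)c1 | intermediate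
12 | tert-butyl 4-[(2,4-dihydroxy-6-pentylbenzoyl)oxy]-2-hydroxy-6-pentylbenzoate | CCCCCc1cc(O)cc(O)c1C(=O)Oc1cc(O)c(C(=O)OC(C)(C)C)c(CCCCC)c1 | intermediate
13 | tert-butyl 2-hydroxy-4-[(2-hydroxy-4-methoxy-6-pentylbenzoyl)oxy]-6-pentylbenzoate | CCCCCc1cc(OC)cc(O)c1C(=O)Oc1cc(O)c(C(=O)OC(C)(C)C)c(CCCCC)c1 | intermediate
14 | tert-butyl 4-[(3-chloro-2-hydroxy-4-methoxy-6-pentylbenzoyl)oxy]-2-hydroxy-6-pentylbenzoate | CCCCCc1cc(OC)c(Cl)c(O)c1C(=O)Oc1cc(O)c(C(=O)OC(C)(C)C)c(CCCCC)c1 | intermediate
15 | 4-[(3-chloro-2-hydroxy-4-methoxy-6-pentylbenzoyl)oxy]-2-hydroxy-6-pentylbenzoic acid | CCCCCc1cc(OC(=O)c2c(CCCCC)cc(OC)c(Cl)c2O)cc(O)c1C(=O)O | target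

**Step count**

Total: 9 steps. Longest linear sequence: 7 steps (steps 1, 3, 5, 6, 7, 8, 9, from compound 1).

**Steps most likely to fail**

Step 6 (key step). The danger is loss of the ring B phenoxide before the ring closes. This can happen by O-acylation from the C5 enol (pyranone formation), by C6-to-C1 Claisen closure, or by E1cB collapse to the acylketene, and each destroys the depside link. The fallback folds ring A before the ester bond exists. It sets out from 6 and comes back at 13. Compound 6 is treated with Et3N in CH2Cl2; the known aldol aromatization of diketo-dioxinones should give 7-hydroxy-2,2-dimethyl-5-pentyl-4H-1,3-benzodioxin-4-one F1. Methylation with MeI and K2CO3 in acetone gives 7-methoxy-2,2-dimethyl-5-pentyl-4H-1,3-benzodioxin-4-one F2. Hydrolysis with KOH in aqueous DMSO and cold acidification gives 2-hydroxy-4-methoxy-6-pentylbenzoic acid F3. F3 is then joined to the 4-OH of 8 with trifluoroacetic anhydride in toluene at rt (mixed-anhydride depside esterification) to give 13.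

Step 8. The danger is poor positional selectivity: attack at C5' (para to the 2'-OH) in place of C3', double chlorination of ring A, or some attack on ring B. The fallback blocks C5' and sets out from 13 and comes back at 14. Para-selective bromination with N-bromosuccinimide in MeCN at 0 °C should give tert-butyl 4-[(5-bromo-2-hydroxy-4-methoxy-6-pentylbenzoyl)oxy]-2-hydroxy-6-pentylbenzoate F4. Chlorination of the one remaining ring A position with SO2Cl2 in CH2Cl2 gives tert-butyl 4-[(5-bromo-3-chloro-2-hydroxy-4-methoxy-6-pentylbenzoyl)oxy]-2-hydroxy-6-pentylbenzoate F5. Hydrogenolysis that takes the C–Br bond in preference to the C–Cl bond (H2, 1 atm, Pd/C, NaOAc, EtOAc, rt, stopped after one equivalent of hydrogen) then gives 14.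

Step 5. The danger is that the acylketene is captured by its own enol oxygen, or dimerizes, faster than the weakly nucleophilic phenol adds; some acylation of the 2-OH is a lesser concern. The fallback is a conventional depside esterification with ring A taken from olivetolic acid. It sets out from 7 and comes back at 12. Benzylation of 7 (BnBr, K2CO3, DMF) gives benzyl 2,4-bis(benzyloxy)-6-pentylbenzoate F6. Saponification (KOH, aqueous DMSO, 90 °C) gives 2,4-bis(benzyloxy)-6-pentylbenzoic acid F7. Coupling of F7 with the 4-OH of 8 (DCC, catalytic DMAP, CH2Cl2) gives tert-butyl 4-{[2,4-bis(benzyloxy)-6-pentylbenzoyl]oxy}-2-hydroxy-6-pentylbenzoate F8. Hydrogenolysis of the two benzyl ethers (H2, Pd/C, EtOAc) gives 12.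

**Further compounds**

F1 | step 6 | 7-hydroxy-2,2-dimethyl-5-pentyl-4H-1,3-benzodioxin-4-one | CCCCCc1cc(O)cc2OC(C)(C)OC(=O)c12
F2 | step 6 | 7-methoxy-2,2-dimethyl-5-pentyl-4H-1,3-benzodioxin-4-one | CCCCCc1cc(OC)cc2OC(C)(C)OC(=O)c12
F3 | step 6 | 2-hydroxy-4-methoxy-6-pentylbenzoic acid | CCCCCc1cc(OC)cc(O)c1C(=O)O
F4 | step 8 | tert-butyl 4-[(5-bromo-2-hydroxy-4-methoxy-6-pentylbenzoyl)oxy]-2-hydroxy-6-pentylbenzoate | CCCCCc1c(Br)c(OC)cc(O)c1C(=O)Oc1cc(O)c(C(=O)OC(C)(C)C)c(CCCCC)c1
F5 | step 8 | tert-butyl 4-[(5-bromo-3-chloro-2-hydroxy-4-methoxy-6-pentylbenzoyl)oxy]-2-hydroxy-6-pentylbenzoate | CCCCCc1c(Br)c(OC)c(Cl)c(O)c1C(=O)Oc1cc(O)c(C(=O)OC(C)(C)C)c(CCCCC)c1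
F6 | step 5 | benzyl 2,4-bis(benzyloxy)-6-pentylbenzoate | CCCCCc1cc(OCc2ccccc2)cc(OCc2ccccc2)c1C(=O)OCc1ccccc1
F7 | step 5 | 2,4-bis(benzyloxy)-6-pentylbenzoic acid | CCCCCc1cc(OCc2ccccc2)cc(OCc2ccccc2)c1C(=O)O
F8 | step 5 | tert-butyl 4-{[2,4-bis(benzyloxy)-6-pentylbenzoyl]oxy}-2-hydroxy-6-pentylbenzoate | CCCCCc1cc(OCc2ccccc2)cc(OCc2ccccc2)c1C(=O)Oc1cc(O)c(C(=O)OC(C)(C)C)c(CCCCC)c1
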